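Ring B is a benzene whose neighbouring carbons C4a and C8a carry the dioxane oxygens O4 and O1. The route therefore disconnects ring B and the dioxane together: two O-alkynyl groups on the threo C2–C3 diol and methyl propiolate supply all six ring B carbons. One ruthenium-catalysed [2+2+2] cycloaddition forms C4a–C8a, C8–C7 and C6–C5, closes both rings and places the ester at C7 and a silicon marker at C5, while C2 and C3 pass through unchanged. The precursor is the (1S,2S)-1-arylpropane-1,2,3-triol derivative with an ethynyl ether on O1, a silylethynyl ether on O4 and a trityl ether on the primary oxygen, made by an Evans glycolate aldol.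

Key step: step 12

Remark on the chemistry: positions are numbered O1, C2 (aryl), C3 (CH2OH), O4, C4a, C5 (OMe), C6, C7 (side chain), C8, C8a; the silicon marker is carried as Me2Si–O–SiMe3, because silicon that bears oxygen can be oxidised to the C5 oxygen by peroxide, whereas halogenating an aryl–SiMe3 bond would attack the trialkoxyphenyl ring first, and the primary alcohol is carried as a trityl ether, which cannot migrate to a neighbouring alkoxide.

Abbreviations: Ar = 3,5-dimethoxy-4-(methoxymethoxy)phenyl; Tr = triphenylmethyl; Sx = pentamethyldisiloxanyl (Me2Si–O–SiMe3).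

Step 1
Reactants: 1 syringaldehyde
Product: 2 3,5-dimethoxy-4-(methoxymethoxy)benzaldehyde
Conditions: MOMCl, i-Pr2NEt, CH2Cl2, 0 °C to rt
Reagents that add atoms: chloromethyl methyl ether, COCCl
Why: O-alkylation of the phenol (acetal-type Williamson etherification) gives a MOM ether that should withstand the boron, hydride, KH and organolithium steps and is cleaved by dilute acid at the end.

Step 2
Reactants: 3 (R)-4-benzyl-2-oxazolidinone; 4 (benzyloxy)acetyl chloride
Product: 5 (R)-4-benzyl-3-[(benzyloxy)acetyl]oxazolidin-2-one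
Conditions: Et3N, DMAP (cat.), CH2Cl2, 0 °C to rt
Reagents that add atoms: none
Why: N-acylation of the oxazolidinone by the acid chloride under amine/DMAP catalysis is a routine imide formation that does not touch the auxiliary stereocentre.

Step 3
Reactants: 5 glycolyl imide; 2 protected aldehyde
Product: 7 (R)-4-benzyl-3-[(2R,3S)-3-Ar-2-(benzyloxy)-3-hydroxypropanoyl]oxazolidin-2-one, via boron Z-enolate 6 (not isolated)
Conditions: Bu2BOTf, Et3N, CH2Cl2, −78 to 0 °C; then 2, −78 to 0 °C; pH 7 buffer, MeOH, H2O2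
Reagents that add atoms: none
Why: Evans syn-aldol, in which the boron Z-enolate reacts through a closed chair transition state and the benzyl group of the (R)-auxiliary shields one enolate face, so that C2 should be set as R and the carbinol carbon as S (syn, the threo pattern that later becomes the trans dioxane).

Step 4
Reactants: 7 aldol adduct
Product: 8 (1S,2S)-1-Ar-2-(benzyloxy)propane-1,3-diol
Conditions: LiBH4, MeOH (1 equiv), THF, 0 °C
Reagents that add atoms: none
Why: Hydride reduction of the N-acyl oxazolidinone (reductive auxiliary cleavage) gives the primary alcohol without touching either stereocentre, the benzyloxy carbon changing from R to S only because the priority order changes.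

Step 5
Reactants: 8 diol
Product: 9 (4S,5S)-4-Ar-5-(benzyloxy)-2,2-dimethyl-1,3-dioxane
Conditions: Me2C(OMe)2, PPTS (cat.), CH2Cl2, rt
Reagents that add atoms: 2,2-dimethoxypropane, COC(C)(C)OC
Why: Acid-catalysed transacetalisation ties the benzylic and the primary hydroxyl into a six-membered acetonide, a protecting group that cannot migrate to a neighbouring alkoxide.

Step 6
Reactants: 9 benzyl ether
Product: 10 (4S,5S)-4-Ar-2,2-dimethyl-1,3-dioxan-5-ol
Conditions: H2 (1 atm), 10% Pd/C, EtOAc, rt
Reagents that add atoms: none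
Why: Catalytic hydrogenolysis removes the unhindered benzyl ether before any alkyne or vinyl chloride is present and under neutral conditions should spare the hindered benzylic C–O bond of the acetal ring.

Step 7
Reactants: 10 alcohol; 11 trichloroethylene
Product: 12 (4S,5S)-4-Ar-5-[(E)-1,2-dichloroethenyloxy]-2,2-dimethyl-1,3-dioxane
Conditions: KH, THF, 0 °C; then 11, −50 °C to rt
Reagents that add atoms: none
Why: The potassium alkoxide dehydrochlorinates trichloroethylene to dichloroacetylene and adds to it in anti fashion (nucleophilic addition to a haloalkyne), a known way to make (E)-1,2-dichlorovinyl ethers of secondary alcohols.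

Step 8
Reactants: 12 acetonide
Product: 13 (1S,2S)-1-Ar-2-[(E)-1,2-dichloroethenyloxy]propane-1,3-diol
Conditions: AcOH/THF/H2O (3:1:1), 40 °C
Reagents that add atoms: none
Why: Mild acid hydrolysis of the acetonide should leave the electron-poor dichlorovinyl ether and the aryl MOM ether intact, since both need stronger acid.

Step 9
Reactants: 13 diol
Product: 14 (1S,2S)-1-Ar-2-[(E)-1,2-dichloroethenyloxy]-3-(triphenylmethoxy)propan-1-ol
Conditions: TrCl, Et3N, DMAP (cat.), CH2Cl2, rt
Reagents that add atoms: trityl chloride, ClC(c1ccccc1)(c1ccccc1)c1ccccc1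
Why: Tritylation (SN1-type etherification) is selective for the primary hydroxyl on steric grounds and gives an ether that cannot migrate in the basic steps and leaves together with the MOM group in the last step.

Step 10
Reactants: 14 trityl ether
Product: 17 (1S,2S)-1-Ar-2-[(Sx-ethynyl)oxy]-3-(triphenylmethoxy)propan-1-ol, via dilithio species 15 (not isolated), via bis-silylated ether 16 (not isolated)
Conditions: n-BuLi (3.3 equiv), THF, −78 to −40 °C; ClSiMe2OSiMe3 (2.3 equiv), −78 to 0 °C; then K2CO3 (cat.), MeOH, 0 °C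
Reagents that add atoms: chloropentamethyldisiloxane, C[Si](C)(C)O[Si](C)(C)Cl
Why: After deprotonation of the alcohol, n-BuLi converts the dichlorovinyl ether into the lithium alkynyl ether (dehydrochlorination then chlorine–lithium exchange), both anions are silylated, and brief basic methanolysis should cleave only the far more labile O–Si bond.

Step 11
Reactants: 17 silyl ynol ether alcohol; 11 trichloroethylene
Product: 20 threo bis(ynol ether) (1S,2S)-1-Ar-1-(ethynyloxy)-2-[(Sx-ethynyl)oxy]-3-(triphenylmethoxy)propane, via dichlorovinyl ether 18 (not isolated), via lithium alkynyl ether 19 (not isolated)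
Conditions: KH, THF, 0 °C; 11, −50 °C to rt; then n-BuLi (2.4 equiv), −78 °C; MeOH, −78 °C
Reagents that add atoms: none
Why: The same alkoxide addition to dichloroacetylene, n-BuLi elimination and protonation should give the terminal benzylic ynol ether, with the alkoxide kept cold and short-lived and n-BuLi kept at −78 °C so that the silyl alkyne and the Si–O–Si link survive.

Step 12
Reactants: 20 bis(ynol ether); 21 methyl propiolate
Product: 22 methyl (2S,3S)-2-Ar-5-Sx-3-[(triphenylmethoxy)methyl]-2,3-dihydro-1,4-benzodioxine-7-carboxylate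
Conditions: Cp*RuCl(cod) (10 mol %), 21 (5 equiv), ClCH2CH2Cl, 20 °C, slow addition of 20
Reagents that add atoms: none
Why: Proposed new method: oxidative coupling of the two tethered ynol ether alkynes at the Cp*RuCl fragment should give a ruthenacyclopentadiene and with it the C4a–C8a bond, after which methyl propiolate inserts and reductive elimination forms C8–C7 and C6–C5 ([2+2+2] cyclotrimerisation). The closest known reaction type is the Cp*RuCl(cod)- or cationic rhodium-catalysed cycloaddition of 1,6- and 1,7-diynes with terminal alkynes, which tolerates silyl alkynes and single alkynyl ethers but has not been run on a diyne in which both alkynes are ynol ethers. The dioxane ring closes in the metallacycle-forming step, as the six-membered ring held by the O1–C2–C3–O4 tether, and benzene ring B closes by alkyne insertion and reductive elimination. No stereocentre is formed; C2 and C3 lie in the tether and are not touched, so the trans arrangement is that of the threo diol. The step needs cross- over homo-trimerisation, which excess propiolate and slow addition of 20 should secure, and the ester at C7 instead of C6, which the bulky silyl terminus should secure because the substituted propiolate carbon bonds to the unhindered C8. It must run near room temperature because the benzylic ynol ether rearranges on heating.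

Step 13
Reactants: 22 aryl disiloxane
Product: 23 methyl (2S,3S)-2-Ar-5-hydroxy-3-[(triphenylmethoxy)methyl]-2,3-dihydro-1,4-benzodioxine-7-carboxylate
Conditions: H2O2 (30% aq.), KF, KHCO3, THF/MeOH, rt
Reagents that add atoms: hydrogen peroxide, OO
Why: Tamao–Fleming oxidation, in which hydroperoxide adds to the oxygen-bearing silicon and the aryl group migrates from silicon to oxygen at the same carbon, is a nucleophilic process that should leave the electron-rich trialkoxyphenyl ring alone.

Step 14
Reactants: 23 phenol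
Product: 24 methyl (2S,3S)-2-Ar-5-methoxy-3-[(triphenylmethoxy)methyl]-2,3-dihydro-1,4-benzodioxine-7-carboxylate
Conditions: MeI, K2CO3, acetone, 50 °C
Reagents that add atoms: iodomethane, CI
Why: Williamson O-methylation of the only free phenol installs the C5 methoxy group without affecting the methyl ester.

Step 15
Reactants: 24 methyl ester
Product: 25 [(2S,3S)-2-Ar-5-methoxy-3-[(triphenylmethoxy)methyl]-2,3-dihydro-1,4-benzodioxin-7-yl]methanol
Conditions: i-Bu2AlH, CH2Cl2, −78 to 0 °C
Reagents that add atoms: none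
Why: Hydride reduction of the aromatic methyl ester to the benzylic alcohol is routine, and trityl, MOM and aryl ethers are inert to the reagent.

Step 16
Reactants: 25 benzylic alcohol
Product: 26 (2S,3S)-2-Ar-5-methoxy-3-[(triphenylmethoxy)methyl]-2,3-dihydro-1,4-benzodioxine-7-carbaldehyde
Conditions: MnO2, CH2Cl2, rt
Reagents that add atoms: none
Why: MnO2 oxidises the benzylic alcohol selectively to the aldehyde without over-oxidation.

Step 17
Reactants: 26 aldehyde; 27 (triphenylphosphoranylidene)acetaldehyde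
Product: 28 (E)-3-[(2S,3S)-2-Ar-5-methoxy-3-[(triphenylmethoxy)methyl]-2,3-dihydro-1,4-benzodioxin-7-yl]prop-2-enal
Conditions: toluene, 80 °C
Reagents that add atoms: none
Why: Wittig olefination with the stabilised formylmethylene ylide should give the (E)-enal, and the conjugated product aldehyde reacts more slowly with the ylide than the aryl aldehyde does.

Step 18
Reactants: 28 protected enal
Product: 29 bilagrewin [(E)-3-[(2S,3S)-2-(4-hydroxy-3,5-dimethoxyphenyl)-3-(hydroxymethyl)-5-methoxy-2,3-dihydro-1,4-benzodioxin-7-yl]prop-2-enal]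
Conditions: aq. HCl (2 M), THF, rt to 40 °C
Reagents that add atoms: none
Why: Acid hydrolysis should remove the trityl ether and the aryl MOM acetal in one operation under conditions too mild to open the benzylic aryl ether of the trans dioxane or to harm the enal.

Compound list
1 | syringaldehyde (4-hydroxy-3,5-dimethoxybenzaldehyde) | COc1cc(C=O)cc(OC)c1O | starting material
2 | 3,5-dimethoxy-4-(methoxymethoxy)benzaldehyde | COCOc1c(OC)cc(C=O)cc1OC | intermediate
3 | (R)-4-benzyl-2-oxazolidinone | O=C1N[C@H](Cc2ccccc2)CO1 | starting material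
4 | (benzyloxy)acetyl chloride | O=C(Cl)COCc1ccccc1 | starting material
5 | (R)-4-benzyl-3-[(benzyloxy)acetyl]oxazolidin-2-one | O=C(COCc1ccccc1)N1[C@H](Cc2ccccc2)COC1=O | intermediate
6 | dibutylboron (Z)-enolate of 5 | CCCCB(CCCC)O/C(=C\OCc1ccccc1)N1[C@H](Cc2ccccc2)COC1=O | intermediate (not isolated)
7 | (R)-4-benzyl-3-[(2R,3S)-2-(benzyloxy)-3-[3,5-dimethoxy-4-(methoxymethoxy)phenyl]-3-hydroxypropanoyl]oxazolidin-2-one | COCOc1c(OC)cc([C@H](O)[C@@H](OCc2ccccc2)C(=O)N2[C@H](Cc3ccccc3)COC2=O)cc1OC | intermediate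
8 | (1S,2S)-2-(benzyloxy)-1-[3,5-dimethoxy-4-(methoxymethoxy)phenyl]propane-1,3-diol | COCOc1c(OC)cc([C@H](O)[C@@H](OCc2ccccc2)CO)cc1OC | intermediate
9 | (4S,5S)-5-(benzyloxy)-4-[3,5-dimethoxy-4-(methoxymethoxy)phenyl]-2,2-dimethyl-1,3-dioxane | COCOc1c(OC)cc([C@@H]2OC(C)(C)OC[C@@H]2OCc3ccccc3)cc1OC | intermediate
10 | (4S,5S)-4-[3,5-dimethoxy-4-(methoxymethoxy)phenyl]-2,2-dimethyl-1,3-dioxan-5-ol | COCOc1c(OC)cc([C@@H]2OC(C)(C)OC[C@@H]2O)cc1OC | intermediate
11 | trichloroethylene | ClC=C(Cl)Cl | starting material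
12 | (4S,5S)-5-[(E)-1,2-dichloroethenyloxy]-4-[3,5-dimethoxy-4-(methoxymethoxy)phenyl]-2,2-dimethyl-1,3-dioxane | COCOc1c(OC)cc([C@@H]2OC(C)(C)OC[C@@H]2O/C(Cl)=C\Cl)cc1OC | intermediate
13 | (1S,2S)-2-[(E)-1,2-dichloroethenyloxy]-1-[3,5-dimethoxy-4-(methoxymethoxy)phenyl]propane-1,3-diol | COCOc1c(OC)cc([C@H](O)[C@@H](O/C(Cl)=C\Cl)CO)cc1OC | intermediate
14 | (1S,2S)-2-[(E)-1,2-dichloroethenyloxy]-1-[3,5-dimethoxy-4-(methoxymethoxy)phenyl]-3-(triphenylmethoxy)propan-1-ol | COCOc1c(OC)cc([C@H](O)[C@@H](O/C(Cl)=C\Cl)COC(c2ccccc2)(c3ccccc3)c4ccccc4)cc1OC | intermediate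
15 | dilithio species: lithium (1S,2S)-1-[3,5-dimethoxy-4-(methoxymethoxy)phenyl]-2-[(lithioethynyl)oxy]-3-(triphenylmethoxy)propan-1-olate | COCOc1c(OC)cc([C@H](O[Li])[C@@H](OC#C[Li])COC(c2ccccc2)(c3ccccc3)c4ccccc4)cc1OC | intermediate (not isolated)
16 | (1S,2S)-1-[3,5-dimethoxy-4-(methoxymethoxy)phenyl]-1-[(pentamethyldisiloxanyl)oxy]-2-{[(pentamethyldisiloxanyl)ethynyl]oxy}-3-(triphenylmethoxy)propane | COCOc1c(OC)cc([C@H](O[Si](C)(C)O[Si](C)(C)C)[C@@H](OC#C[Si](C)(C)O[Si](C)(C)C)COC(c2ccccc2)(c3ccccc3)c4ccccc4)cc1OC | intermediate (not isolated)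
17 | (1S,2S)-1-[3,5-dimethoxy-4-(methoxymethoxy)phenyl]-2-{[(pentamethyldisiloxanyl)ethynyl]oxy}-3-(triphenylmethoxy)propan-1-ol | COCOc1c(OC)cc([C@H](O)[C@@H](OC#C[Si](C)(C)O[Si](C)(C)C)COC(c2ccccc2)(c3ccccc3)c4ccccc4)cc1OC | intermediate
18 | (1S,2S)-1-[(E)-1,2-dichloroethenyloxy]-1-[3,5-dimethoxy-4-(methoxymethoxy)phenyl]-2-{[(pentamethyldisiloxanyl)ethynyl]oxy}-3-(triphenylmethoxy)propane | COCOc1c(OC)cc([C@H](O/C(Cl)=C\Cl)[C@@H](OC#C[Si](C)(C)O[Si](C)(C)C)COC(c2ccccc2)(c3ccccc3)c4ccccc4)cc1OC | intermediate (not isolated)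
19 | lithium acetylide of 20 (O1-lithioethynyl ether) | COCOc1c(OC)cc([C@H](OC#C[Li])[C@@H](OC#C[Si](C)(C)O[Si](C)(C)C)COC(c2ccccc2)(c3ccccc3)c4ccccc4)cc1OC | intermediate (not isolated)
20 | threo bis(ynol ether): (1S,2S)-1-[3,5-dimethoxy-4-(methoxymethoxy)phenyl]-1-(ethynyloxy)-2-{[(pentamethyldisiloxanyl)ethynyl]oxy}-3-(triphenylmethoxy)propane | COCOc1c(OC)cc([C@H](OC#C)[C@@H](OC#C[Si](C)(C)O[Si](C)(C)C)COC(c2ccccc2)(c3ccccc3)c4ccccc4)cc1OC | intermediate
21 | methyl propiolate | C#CC(=O)OC | starting material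
22 | methyl (2S,3S)-2-[3,5-dimethoxy-4-(methoxymethoxy)phenyl]-5-(pentamethyldisiloxanyl)-3-[(triphenylmethoxy)methyl]-2,3-dihydro-1,4-benzodioxine-7-carboxylate | COCOc1c(OC)cc([C@@H]2Oc3cc(C(=O)OC)cc([Si](C)(C)O[Si](C)(C)C)c3O[C@H]2COC(c4ccccc4)(c5ccccc5)c6ccccc6)cc1OC | intermediate
23 | methyl (2S,3S)-2-[3,5-dimethoxy-4-(methoxymethoxy)phenyl]-5-hydroxy-3-[(triphenylmethoxy)methyl]-2,3-dihydro-1,4-benzodioxine-7-carboxylate | COCOc1c(OC)cc([C@@H]2Oc3cc(C(=O)OC)cc(O)c3O[C@H]2COC(c4ccccc4)(c5ccccc5)c6ccccc6)cc1OC | intermediate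
24 | methyl (2S,3S)-2-[3,5-dimethoxy-4-(methoxymethoxy)phenyl]-5-methoxy-3-[(triphenylmethoxy)methyl]-2,3-dihydro-1,4-benzodioxine-7-carboxylate | COCOc1c(OC)cc([C@@H]2Oc3cc(C(=O)OC)cc(OC)c3O[C@H]2COC(c4ccccc4)(c5ccccc5)c6ccccc6)cc1OC | intermediate
25 | [(2S,3S)-2-[3,5-dimethoxy-4-(methoxymethoxy)phenyl]-5-methoxy-3-[(triphenylmethoxy)methyl]-2,3-dihydro-1,4-benzodioxin-7-yl]methanol | COCOc1c(OC)cc([C@@H]2Oc3cc(CO)cc(OC)c3O[C@H]2COC(c4ccccc4)(c5ccccc5)c6ccccc6)cc1OC | intermediate
26 | (2S,3S)-2-[3,5-dimethoxy-4-(methoxymethoxy)phenyl]-5-methoxy-3-[(triphenylmethoxy)methyl]-2,3-dihydro-1,4-benzodioxine-7-carbaldehyde | COCOc1c(OC)cc([C@@H]2Oc3cc(C=O)cc(OC)c3O[C@H]2COC(c4ccccc4)(c5ccccc5)c6ccccc6)cc1OC | intermediate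
27 | (triphenylphosphoranylidene)acetaldehyde | O=CC=P(c1ccccc1)(c1ccccc1)c1ccccc1 | starting material
28 | (E)-3-[(2S,3S)-2-[3,5-dimethoxy-4-(methoxymethoxy)phenyl]-5-methoxy-3-[(triphenylmethoxy)methyl]-2,3-dihydro-1,4-benzodioxin-7-yl]prop-2-enal | COCOc1c(OC)cc([C@@H]2Oc3cc(/C=C/C=O)cc(OC)c3O[C@H]2COC(c4ccccc4)(c5ccccc5)c6ccccc6)cc1OC | intermediate
29 | bilagrewin, (E)-3-[(2S,3S)-2-(4-hydroxy-3,5-dimethoxyphenyl)-3-(hydroxymethyl)-5-methoxy-2,3-dihydro-1,4-benzodioxin-7-yl]prop-2-enal | COc1cc([C@@H]2Oc3cc(/C=C/C=O)cc(OC)c3O[C@H]2CO)cc(OC)c1O | target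

Total step count: 18. Longest linear sequence: 17 steps (step 1 and steps 3–18 from syringaldehyde; the branch through step 2 is equally long).

Steps most likely to fail

1. Step 12 (the key cycloaddition). The terminal ynol ether may deactivate the ruthenium catalyst, the alkynes may homo-oligomerise instead of cross-trimerising, the benzylic ynol ether may rearrange before the metal captures it, or propiolate may insert with the wrong orientation. Within the same approach the catalyst can be changed to [Rh(cod)2]BF4 with BINAP. The fallback uses known chemistry, leaves the alkyne route at alcohol 10 and returns at ester 24. The potassium alkoxide of 10 (KHMDS, THF, −20 °C to rt) displaces fluoride from methyl 3-bromo-4-fluoro-5-methoxybenzoate by nucleophilic aromatic substitution para to the ester, which gives aryl ether acetonide F1. Aqueous acetic acid frees diol F2, and trityl chloride protects the primary hydroxyl to give bromo alcohol F3. Palladium-catalysed intramolecular aryl ether formation (Pd(OAc)2, 2-(di-tert-butylphosphino)-1,1'-binaphthyl, Cs2CO3, toluene, 70 °C) then joins O1 to C8a and gives 24 with both stereocentres untouched.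

2. Step 11 (second ynol ether). The potassium alkoxide may attack the neighbouring silyl alkyne before trichloroethylene traps it, by silyl transfer to oxygen or by ring closure onto the ynol ether, and n-BuLi may cleave a bond to silicon. The free hydroxyl of 17 may also add to the ynol ether on acidic surfaces, so 17 should be used at once. The fallback sets out from 17 and returns at 20 without ever forming an alkoxide next to the silyl alkyne. Alcohol 17 is formylated with acetic formic anhydride and pyridine to formate F4. PPh3 and CCl4 (Wittig-type dichloromethylenation, THF, 60 °C) convert the formate carbonyl into 2,2-dichlorovinyl ether F5. n-BuLi at −78 °C followed by methanol then gives 20.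

3. Step 17 (Wittig). The product enal may react a second time with the ylide (over-homologation to the dienal), or conversion may stall. The fallback sets out from aldehyde 26 and returns at enal 28. Horner–Wadsworth–Emmons olefination with triethyl phosphonoacetate and NaH gives cinnamate ester F6, i-Bu2AlH reduces it to allylic alcohol F7, and MnO2 oxidises that to 28.

Further compounds
F1 | step 12 | methyl 3-bromo-4-{[(4S,5S)-4-[3,5-dimethoxy-4-(methoxymethoxy)phenyl]-2,2-dimethyl-1,3-dioxan-5-yl]oxy}-5-methoxybenzoate | COCOc1c(OC)cc([C@@H]2OC(C)(C)OC[C@@H]2Oc3c(Br)cc(C(=O)OC)cc3OC)cc1OC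
F2 | step 12 | methyl 3-bromo-4-{[(1S,2S)-1-[3,5-dimethoxy-4-(methoxymethoxy)phenyl]-1,3-dihydroxypropan-2-yl]oxy}-5-methoxybenzoate | COCOc1c(OC)cc([C@H](O)[C@@H](Oc2c(Br)cc(C(=O)OC)cc2OC)CO)cc1OC
F3 | step 12 | methyl 3-bromo-4-{[(1S,2S)-1-[3,5-dimethoxy-4-(methoxymethoxy)phenyl]-1-hydroxy-3-(triphenylmethoxy)propan-2-yl]oxy}-5-methoxybenzoate | COCOc1c(OC)cc([C@H](O)[C@@H](Oc2c(Br)cc(C(=O)OC)cc2OC)COC(c3ccccc3)(c4ccccc4)c5ccccc5)cc1OC
F4 | step 11 | (1S,2S)-1-[3,5-dimethoxy-4-(methoxymethoxy)phenyl]-2-{[(pentamethyldisiloxanyl)ethynyl]oxy}-3-(triphenylmethoxy)propyl formate | COCOc1c(OC)cc([C@H](OC=O)[C@@H](OC#C[Si](C)(C)O[Si](C)(C)C)COC(c2ccccc2)(c3ccccc3)c4ccccc4)cc1OC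
F5 | step 11 | (1S,2S)-1-(2,2-dichloroethenyloxy)-1-[3,5-dimethoxy-4-(methoxymethoxy)phenyl]-2-{[(pentamethyldisiloxanyl)ethynyl]oxy}-3-(triphenylmethoxy)propane | COCOc1c(OC)cc([C@H](OC=C(Cl)Cl)[C@@H](OC#C[Si](C)(C)O[Si](C)(C)C)COC(c2ccccc2)(c3ccccc3)c4ccccc4)cc1OC
F6 | step 17 | ethyl (E)-3-[(2S,3S)-2-[3,5-dimethoxy-4-(methoxymethoxy)phenyl]-5-methoxy-3-[(triphenylmethoxy)methyl]-2,3-dihydro-1,4-benzodioxin-7-yl]prop-2-enoate | COCOc1c(OC)cc([C@@H]2Oc3cc(/C=C/C(=O)OCC)cc(OC)c3O[C@H]2COC(c4ccccc4)(c5ccccc5)c6ccccc6)cc1OC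
F7 | step 17 | (E)-3-[(2S,3S)-2-[3,5-dimethoxy-4-(methoxymethoxy)phenyl]-5-methoxy-3-[(triphenylmethoxy)methyl]-2,3-dihydro-1,4-benzodioxin-7-yl]prop-2-en-1-ol | COCOc1c(OC)cc([C@@H]2Oc3cc(/C=C/CO)cc(OC)c3O[C@H]2COC(c4ccccc4)(c5ccccc5)c6ccccc6)cc1OC
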